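**Plan**

- Retrosynthesis: the butenolide is opened at C8=C17 and at the lactone C–O bond (Horner–Wadsworth–Emmons), the ten-membered ring at C4–C5 (B-alkyl Suzuki–Miyaura), the chain at C2–C3 (vinyl addition), and the six-membered ring at C1–C14 and C10–C11 in one [4+2] event.
- Enabling feature: the ring C1/C10–C14 carries oxygen at C14 and C12 (1,3-related) next to the quaternary C1 that bears the C2 carbinol. With C12 read as a ketone, this is the adduct of a 1-alkoxy-3-silyloxy diene (C11–C14) and an (E)-2-methyl enal (C2–C1=C10); the trans C2/C9 ring fusion is the E geometry of the enal.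
- Forward order: D-glyceraldehyde acetonide gives the enal (C6–C10, C1, C2) and pent-1-yn-3-ol gives the diene. The Diels–Alder step makes the cyclohexane, the C12 ketone becomes the C11=C12 alkene and then the β-epoxide, the ten-membered ring is closed at C4–C5, and the butenolide is made last.
- Stereochemistry: C7 comes from D-glyceraldehyde; C1, C10 and C14 from the catalyst-controlled endo cycloaddition; C2 from chelation to the C14 ether; C11/C12 from a chiral ketone catalyst; 5Z from a Z-iodoalkene. C8 is a relay centre that is oxidised away.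

Key step: step 7

Remark: briarane numbering is used for all intermediates (C1 quaternary ring-fusion carbon, C2 butanoyloxy carbon, C5=C6 alkene, C7 lactone carbinol carbon, C8/C17/C19 butenolide carbons, C9 CH2, C10 ring-fusion CH, C11/C12 epoxide, C14 acetoxy carbon). β is the ring face of the C1 methyl group and α the opposite face. The phosphonate α-carbon in 25–27 is an inconsequential epimer mixture.

Step 1
Reactants: 1 (R)-2,2-dimethyl-1,3-dioxolane-4-carbaldehyde (D-glyceraldehyde acetonide)
Product: 2 (S)-1-[(4R)-2,2-dimethyl-1,3-dioxolan-4-yl]but-3-en-1-ol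
Conditions: Zn dust, allyl bromide, THF/sat. aq NH4Cl, 0 °C → rt
Reagents that add atoms: allyl bromide, C=CCBr
Why: Barbier allylation of the α-alkoxy aldehyde should follow the Felkin–Anh (anti) mode and give the 8S alcohol, a relay centre that keeps later intermediates single isomers and is removed by oxidation in step 24.

Step 2
Reactants: 2 (S)-1-[(4R)-2,2-dimethyl-1,3-dioxolan-4-yl]but-3-en-1-ol
Product: 3 tert-butyldimethylsilyl ether of 2
Conditions: TBSCl, imidazole, DMF, rt
Reagents that add atoms: tert-butyldimethylsilyl chloride, CC(C)(C)[Si](C)(C)Cl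
Why: Routine silylation of a secondary alcohol gives an ether that should survive every step up to its planned removal in step 23.

Step 3
Reactants: 3 tert-butyldimethylsilyl ether of 2
Product: 4 (2E,5S)-5-(tert-butyldimethylsilyloxy)-5-[(4R)-2,2-dimethyl-1,3-dioxolan-4-yl]-2-methylpent-2-enal
Conditions: methacrolein (5 equiv), second-generation Hoveyda–Grubbs catalyst RuCl2(H2IMes)(=CH–C6H4-2-OiPr) (5 mol %), CH2Cl2, 40 °C
Reagents that add atoms: methacrolein, C=C(C)C=O
Why: Olefin cross-metathesis of an unhindered terminal alkene with methacrolein is a known route to 2-methyl enals and should give the E isomer (formyl trans to C9) under thermodynamic control.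

Step 4
Reactants: 5 pent-1-yn-3-ol (racemic)
Product: 6 pent-1-yn-3-one
Conditions: Dess–Martin periodinane, CH2Cl2, 0 °C → rt
Reagents that add atoms: none
Why: Dess–Martin oxidation of a propargylic alcohol gives the ynone under neutral conditions; the volatile product is used as a solution.

Step 5
Reactants: 6 pent-1-yn-3-one
Product: 7 (E)-1-(4-methoxybenzyloxy)pent-1-en-3-one
Conditions: 4-methoxybenzyl alcohol, DABCO (10 mol %), CH2Cl2, 0 °C → rt
Reagents that add atoms: 4-methoxybenzyl alcohol, COc1ccc(CO)cc1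
Why: Amine-catalysed oxa-Michael addition of an alcohol to a terminal ynone is known to give the E β-alkoxy enone, which installs the future C14 oxygen as a chelating, oxidatively removable ether.

Step 6
Reactants: 7 (E)-1-(4-methoxybenzyloxy)pent-1-en-3-one
Product: 8 (1E,3Z)-1-(4-methoxybenzyloxy)-3-(triisopropylsilyloxy)penta-1,3-diene
Conditions: TIPSOTf, Et3N, Et2O, 0 °C
Reagents that add atoms: triisopropylsilyl trifluoromethanesulfonate, CC(C)[Si](C(C)C)(C(C)C)OS(=O)(=O)C(F)(F)F
Why: Soft enolisation of the ethyl ketone should give the Z silyl enol ether (methyl on the outside of the s-cis diene), that is a 4-methyl Danishefsky-type diene.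

Step 7
Reactants: 4 (2E,5S)-5-(tert-butyldimethylsilyloxy)-5-[(4R)-2,2-dimethyl-1,3-dioxolan-4-yl]-2-methylpent-2-enal; 8 (1E,3Z)-1-(4-methoxybenzyloxy)-3-(triisopropylsilyloxy)penta-1,3-diene
Product: 9 Diels–Alder adduct (C1 formyl/methyl quaternary centre; 14α-OPMB cis to formyl; 12-OTIPS enol ether at C12=C13; 11α-methyl; 10α-H)
Conditions: B-(o-tolyl)oxazaborolidine of (R)-α,α-diphenylprolinol (20 mol %), (CF3SO2)2NH (18 mol %), CH2Cl2, −78 → −40 °C; Et3N quench
Reagents that add atoms: none
Why: The triflimide-activated oxazaborolidinium binds the formyl oxygen of 4 (with a formyl C–H···O contact) and lowers the LUMO of the s-trans enal, so that 8 adds in an asynchronous concerted [4+2] cycloaddition in which the nucleophilic enol-ether terminus C11 bonds first to the β-carbon C10 and the alkoxy-bearing C14 then closes onto C1; the closest known reaction type is the chiral oxazaborolidinium-catalysed Diels–Alder reaction of 2-methyl enals with 2-silyloxy and 1-oxy dienes. One ring is closed, the cyclohexene C1–C14–C13–C12–C11–C10, in an intermolecular suprafacial–suprafacial mode with no tether. C1 and C10 come out trans (C2 versus C9) because the E geometry of the enal is transferred, C14–O comes out cis to the formyl group through the endo-formyl transition state, and C11 (methyl outside in the Z enol ether) is set cis to C14–O but is erased in step 11. The absolute sense is set by the catalyst: in the accepted binding model the S catalyst leaves open the C1 face on which formyl, C10 and methyl run clockwise, so the R catalyst is chosen to expose the required opposite face (C1 si, C10 re), and the remote C7/C8 centres should not override it. Regioselectivity is secured because both donors of the diene (C14–OPMB, C12–OSi) make C11 its nucleophilic end and the bound formyl group makes C10 the electrophilic end. Selectivity for the C=C bond over the formyl C=O (hetero-Diels–Alder or Mukaiyama aldol) is also needed and should be favoured by the bulky triisopropylsilyl enol ether and the shielded, catalyst-bound carbonyl group.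

Step 8
Reactants: 9 Diels–Alder adduct
Product: 10 (2S)-vinyl carbinol (C2–OH, C3=C4 vinyl)
Conditions: MgBr2·OEt2 (2 equiv), CH2Cl2, −78 °C; then vinylmagnesium bromide (THF), −78 °C
Reagents that add atoms: vinylmagnesium bromide, C=C[Mg]Br
Why: Cram-chelate addition to the β-alkoxy aldehyde: magnesium bridges C2=O and the cis C14–OPMB, and the Grignard reagent attacks the convex face of the cis-fused chelate (the side of the C1 methyl, away from C10), which should give 2S.

Step 9
Reactants: 10 (2S)-vinyl carbinol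
Product: 11 C2 butanoate
Conditions: butanoic anhydride, DMAP, Et3N, CH2Cl2, rt
Reagents that add atoms: butanoic anhydride, CCCC(=O)OC(=O)CCC
Why: DMAP-catalysed acylation installs the butanoate of the target on the only free hydroxyl group.

Step 10
Reactants: 11 C2 butanoate
Product: 12 C12 ketone (β-alkoxy ketone, 14-OPMB kept)
Conditions: TBAF/AcOH (1:1), THF, −20 °C
Reagents that add atoms: none
Why: Buffered fluoride cleaves the silyl enol ether much faster than the alkyl TBS ether, and immediate protonation of the enolate should prevent β-elimination of the C14 ether.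

Step 11
Reactants: 12 C12 ketone
Product: 13 C11=C12 enol triflate (12-OTf, 11-methyl)
Conditions: Tf2O, 2,6-di-tert-butyl-4-methylpyridine, CH2Cl2, 0 °C → rt
Reagents that add atoms: trifluoromethanesulfonic anhydride, O=S(=O)(OS(=O)(=O)C(F)(F)F)C(F)(F)F
Why: O-triflation of the ketone with a hindered pyridine base is known to favour the more substituted enol triflate, here by loss of the axial C11–H, which removes the temporary C11 centre.

Step 12
Reactants: 13 C11=C12 enol triflate
Product: 14 C11=C12 alkene (11-methyl, 12-H)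
Conditions: Pd(OAc)2 (5 mol %), PPh3, HCO2H, n-Bu3N, DMF, 50 °C
Reagents that add atoms: none
Why: Formate reduction of a vinyl triflate; oxidative addition of zerovalent palladium to the triflate should be much faster than ionisation of the hindered secondary allylic butanoate at C2.

Step 13
Reactants: 14 C11=C12 alkene
Product: 15 C14 alcohol
Conditions: DDQ, CH2Cl2/pH 7 buffer, 0 °C
Reagents that add atoms: none
Why: Oxidative cleavage of the 4-methoxybenzyl ether leaves the alkenes, the esters and the silyl ether untouched, and the neutral buffer should suppress migration of the C2 butanoate.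

Step 14
Reactants: 15 C14 alcohol
Product: 16 C14 acetate
Conditions: Ac2O, DMAP, pyridine, rt
Reagents that add atoms: acetic anhydride, CC(=O)OC(C)=O
Why: Acetylation installs the second ester of the target on the only free hydroxyl group.

Step 15
Reactants: 16 C14 acetate
Product: 17 C6,C7 diol
Conditions: AcOH/THF/H2O (3:1:1), rt
Reagents that add atoms: none
Why: Mild acid hydrolysis of the terminal acetonide is done before the acid-sensitive epoxide exists and should leave the secondary TBS ether and both esters in place.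

Step 16
Reactants: 17 C6,C7 diol
Product: 18 C6,C7 bis(triethylsilyl) ether
Conditions: TESOTf, 2,6-lutidine, CH2Cl2, −78 °C
Reagents that add atoms: triethylsilyl trifluoromethanesulfonate, CC[Si](CC)(CC)OS(=O)(=O)C(F)(F)F
Why: Silylation of both hydroxyl groups prepares the selective oxidation of step 18 and is placed before epoxidation because silyl triflates open epoxides.

Step 17
Reactants: 18 C6,C7 bis(triethylsilyl) ether
Product: 19 11β,12β-epoxide
Conditions: ent-Shi ketone (L-fructose series, 30 mol %), Oxone (2KHSO5·KHSO4·K2SO4), K2CO3, n-Bu4NHSO4, MeCN/CH2(OMe)2/aq. borate buffer (pH 10.5), 0 °C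
Reagents that add atoms: potassium peroxymonosulfate (active component of Oxone), [K+].[O-]S(=O)(=O)OO
Why: Shi epoxidation: the chiral dioxirane reacts through a spiro transition state with the electron-rich trisubstituted C11=C12 alkene far faster than with the terminal vinyl group, and the L-series ketone should deliver oxygen to the β face (the face of the C1 methyl and of C9), setting C11 and C12 by reagent control.

Step 18
Reactants: 19 11β,12β-epoxide
Product: 20 C6 aldehyde (7-OTES)
Conditions: (COCl)2, DMSO, CH2Cl2, −78 → −30 °C; Et3N, −78 → 0 °C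
Reagents that add atoms: none
Why: Swern conditions are known to convert a primary triethylsilyl ether directly into the aldehyde while a secondary one survives, and the base-free low-temperature profile should keep C7 from epimerising.

Step 19
Reactants: 20 C6 aldehyde
Product: 21 (Z)-iodoalkene (C6H=C5(I)CH3, iodine cis to C7)
Conditions: EtPPh3I, n-BuLi, THF, 0 °C; I2, −78 °C; NaN(SiMe3)2, −20 °C; then 20, −78 → −20 °C
Reagents that add atoms: ethyltriphenylphosphonium iodide, CC[P+](c1ccccc1)(c1ccccc1)c1ccccc1.[I-]; iodine, II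
Why: Stork–Zhao-type Wittig olefination with the α-iodoethylidene ylide is known to give (Z)-2-iodoalk-2-enes from aldehydes, which fixes the later 5Z geometry.

Step 20
Reactants: 21 (Z)-iodoalkene
Product: 23 ten-membered carbocycle (5Z alkene; 7-OTES; 8-OTBS), via alkylborane 22 (not isolated)
Conditions: 9-BBN dimer, THF, rt; then Pd(dppf)Cl2 (10 mol %), AsPh3, Cs2CO3, DMF/THF/H2O, 40 °C, syringe-pump addition (2 mM)
Reagents that add atoms: none
Why: Anti-Markovnikov hydroboration of the only terminal alkene puts boron on C4, and the intramolecular B-alkyl Suzuki–Miyaura coupling with the C5 iodide forms C4–C5 with retention of alkene geometry, so that C4 ends up cis to C7.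

Step 21
Reactants: 23 ten-membered carbocycle
Product: 24 C7 alcohol
Conditions: HF·pyridine, pyridine, THF, 0 °C
Reagents that add atoms: none
Why: Buffered HF·pyridine removes the allylic triethylsilyl ether selectively in the presence of the TBS ether, the epoxide and the esters.

Step 22
Reactants: 24 C7 alcohol
Product: 25 C7 2-(diethoxyphosphoryl)propanoate
Conditions: 2-(diethoxyphosphoryl)propanoic acid, DCC, DMAP, CH2Cl2, 0 °C → rt
Reagents that add atoms: 2-(diethoxyphosphoryl)propanoic acid, CCOP(=O)(OCC)C(C)C(=O)O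
Why: Steglich esterification proceeds with retention at C7 and brings in C17, C18 and C19 of the butenolide.

Step 23
Reactants: 25 C7 2-(diethoxyphosphoryl)propanoate
Product: 26 C8 alcohol
Conditions: HF·pyridine, pyridine, THF, 0 °C → rt
Reagents that add atoms: none
Why: Acidic fluoride cleaves the TBS ether without the 1,2-acyl migration from O7 to O8 that basic fluoride could cause.

Step 24
Reactants: 26 C8 alcohol
Product: 28 target (1S,2S,5Z,7R,10R,11R,12S,14S)-14-acetoxy-2-butanoyloxy-11,12-epoxybriara-5,8(17)-dien-18,7-olide, via keto phosphonate 27 (not isolated)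
Conditions: Dess–Martin periodinane, NaHCO3, CH2Cl2, 0 °C; then LiCl, i-Pr2NEt, MeCN, rt
Reagents that add atoms: none
Why: Oxidation removes the C8 relay centre, and the intramolecular Horner–Wadsworth–Emmons reaction of the α-acyloxy ketone under Masamune–Roush conditions closes the butenolide (C8=C17) mildly enough to keep C7 from epimerising.

**Compound list**

1 | (R)-2,2-dimethyl-1,3-dioxolane-4-carbaldehyde | O=C[C@H]1COC(C)(C)O1 | starting material
2 | (S)-1-[(4R)-2,2-dimethyl-1,3-dioxolan-4-yl]but-3-en-1-ol | C=CC[C@H](O)[C@H]1COC(C)(C)O1 | intermediate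
3 | TBS ether of 2 | C=CC[C@H](O[Si](C)(C)C(C)(C)C)[C@H]1COC(C)(C)O1 | intermediate
4 | (2E,5S)-5-(tert-butyldimethylsilyloxy)-5-[(4R)-2,2-dimethyl-1,3-dioxolan-4-yl]-2-methylpent-2-enal | O=C/C(C)=C/C[C@H](O[Si](C)(C)C(C)(C)C)[C@H]1COC(C)(C)O1 | intermediate
5 | pent-1-yn-3-ol (racemic) | CCC(O)C#C | starting material
6 | pent-1-yn-3-one | CCC(=O)C#C | intermediate
7 | (E)-1-(4-methoxybenzyloxy)pent-1-en-3-one | CCC(=O)/C=C/OCc1ccc(OC)cc1 | intermediate
8 | (1E,3Z)-1-(4-methoxybenzyloxy)-3-(triisopropylsilyloxy)penta-1,3-diene | COc1ccc(CO/C=C/C(O[Si](C(C)C)(C(C)C)C(C)C)=C/C)cc1 | intermediate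
9 | Diels–Alder adduct: cyclohex-3-ene with C1 (β-methyl, α-formyl), 14α-OPMB, 12-OTIPS enol ether (C12=C13), 11α-methyl, 10α-H, and at C10 the β side chain CH2–(8S)-CH(OTBS)–(7R)-dioxolane | O=C[C@@]1(C)[C@@H](OCc2ccc(OC)cc2)C=C(O[Si](C(C)C)(C(C)C)C(C)C)[C@@H](C)[C@@H]1C[C@H](O[Si](C)(C)C(C)(C)C)[C@H]1COC(C)(C)O1 | intermediate
10 | (2S)-vinyl carbinol from 9 | C=C[C@H](O)[C@@]1(C)[C@@H](OCc2ccc(OC)cc2)C=C(O[Si](C(C)C)(C(C)C)C(C)C)[C@@H](C)[C@@H]1C[C@H](O[Si](C)(C)C(C)(C)C)[C@H]1COC(C)(C)O1 | intermediate
11 | C2 butanoate of 10 | C=C[C@H](OC(=O)CCC)[C@@]1(C)[C@@H](OCc2ccc(OC)cc2)C=C(O[Si](C(C)C)(C(C)C)C(C)C)[C@@H](C)[C@@H]1C[C@H](O[Si](C)(C)C(C)(C)C)[C@H]1COC(C)(C)O1 | intermediate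
12 | C12 ketone (14α-OPMB, 11α-methyl) | C=C[C@H](OC(=O)CCC)[C@@]1(C)[C@@H](OCc2ccc(OC)cc2)CC(=O)[C@@H](C)[C@@H]1C[C@H](O[Si](C)(C)C(C)(C)C)[C@H]1COC(C)(C)O1 | intermediate
13 | C11=C12 enol triflate | C=C[C@H](OC(=O)CCC)[C@@]1(C)[C@@H](OCc2ccc(OC)cc2)CC(OS(=O)(=O)C(F)(F)F)=C(C)[C@@H]1C[C@H](O[Si](C)(C)C(C)(C)C)[C@H]1COC(C)(C)O1 | intermediate
14 | C11=C12 alkene (14α-OPMB) | C=C[C@H](OC(=O)CCC)[C@@]1(C)[C@@H](OCc2ccc(OC)cc2)CC=C(C)[C@@H]1C[C@H](O[Si](C)(C)C(C)(C)C)[C@H]1COC(C)(C)O1 | intermediate
15 | 14α-alcohol | C=C[C@H](OC(=O)CCC)[C@@]1(C)[C@@H](O)CC=C(C)[C@@H]1C[C@H](O[Si](C)(C)C(C)(C)C)[C@H]1COC(C)(C)O1 | intermediate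
16 | 14α-acetate | C=C[C@H](OC(=O)CCC)[C@@]1(C)[C@@H](OC(C)=O)CC=C(C)[C@@H]1C[C@H](O[Si](C)(C)C(C)(C)C)[C@H]1COC(C)(C)O1 | intermediate
17 | C6,C7 diol | C=C[C@H](OC(=O)CCC)[C@@]1(C)[C@@H](OC(C)=O)CC=C(C)[C@@H]1C[C@H](O[Si](C)(C)C(C)(C)C)[C@H](O)CO | intermediate
18 | C6,C7 bis(triethylsilyl) ether | C=C[C@H](OC(=O)CCC)[C@@]1(C)[C@@H](OC(C)=O)CC=C(C)[C@@H]1C[C@H](O[Si](C)(C)C(C)(C)C)[C@H](O[Si](CC)(CC)CC)CO[Si](CC)(CC)CC | intermediate
19 | 11β,12β-epoxide (20-methyl α) | C=C[C@H](OC(=O)CCC)[C@@]1(C)[C@@H](OC(C)=O)C[C@@H]2O[C@]2(C)[C@@H]1C[C@H](O[Si](C)(C)C(C)(C)C)[C@H](O[Si](CC)(CC)CC)CO[Si](CC)(CC)CC | intermediate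
20 | C6 aldehyde (7-OTES, 8-OTBS) | C=C[C@H](OC(=O)CCC)[C@@]1(C)[C@@H](OC(C)=O)C[C@@H]2O[C@]2(C)[C@@H]1C[C@H](O[Si](C)(C)C(C)(C)C)[C@H](O[Si](CC)(CC)CC)C=O | intermediate
21 | (Z)-iodoalkene C7–CH=C(I)CH3 | C=C[C@H](OC(=O)CCC)[C@@]1(C)[C@@H](OC(C)=O)C[C@@H]2O[C@]2(C)[C@@H]1C[C@H](O[Si](C)(C)C(C)(C)C)[C@H](O[Si](CC)(CC)CC)/C=C(\I)C | intermediate
22 | alkylborane (C4–9-BBN adduct of 21) | C1CCC2CCCC1B2CC[C@H](OC(=O)CCC)[C@@]3(C)[C@@H](OC(C)=O)C[C@@H]4O[C@]4(C)[C@@H]3C[C@H](O[Si](C)(C)C(C)(C)C)[C@H](O[Si](CC)(CC)CC)/C=C(\I)C | intermediate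
23 | ten-membered carbocycle (5Z; 7-OTES; 8-OTBS) | CCCC(=O)O[C@H]1CC/C(C)=C\[C@@H](O[Si](CC)(CC)CC)[C@@H](O[Si](C)(C)C(C)(C)C)C[C@H]2[C@@]3(C)O[C@H]3C[C@H](OC(C)=O)[C@]12C | intermediate
24 | macrocyclic C7 alcohol | CCCC(=O)O[C@H]1CC/C(C)=C\[C@@H](O)[C@@H](O[Si](C)(C)C(C)(C)C)C[C@H]2[C@@]3(C)O[C@H]3C[C@H](OC(C)=O)[C@]12C | intermediate
25 | C7 2-(diethoxyphosphoryl)propanoate (8-OTBS) | CCCC(=O)O[C@H]1CC/C(C)=C\[C@@H](OC(=O)C(C)P(=O)(OCC)OCC)[C@@H](O[Si](C)(C)C(C)(C)C)C[C@H]2[C@@]3(C)O[C@H]3C[C@H](OC(C)=O)[C@]12C | intermediate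
26 | C8 alcohol | CCCC(=O)O[C@H]1CC/C(C)=C\[C@@H](OC(=O)C(C)P(=O)(OCC)OCC)[C@@H](O)C[C@H]2[C@@]3(C)O[C@H]3C[C@H](OC(C)=O)[C@]12C | intermediate
27 | keto phosphonate (C8 ketone) | CCCC(=O)O[C@H]1CC/C(C)=C\[C@@H](OC(=O)C(C)P(=O)(OCC)OCC)C(=O)C[C@H]2[C@@]3(C)O[C@H]3C[C@H](OC(C)=O)[C@]12C | intermediate
28 | (1S,2S,5Z,7R,10R,11R,12S,14S)-14-acetoxy-2-butanoyloxy-11,12-epoxybriara-5,8(17)-dien-18,7-olide | CCCC(=O)O[C@H]1CC/C(C)=C\[C@H]2OC(=O)C(C)=C2C[C@H]2[C@@]3(C)O[C@H]3C[C@H](OC(C)=O)[C@]12C | target

**Step count and risks**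

Total step count: 24. Longest linear sequence: 21 steps (steps 1–3 then 7–24, or steps 4–6 then 7–24).

Steps most likely to fail:

1. Step 7. The silyl enol ether may add to the Lewis-acid-bound formyl group (hetero-Diels–Alder or Mukaiyama aldol) instead of the C=C bond, the acid-labile diene may decompose, or the facial sense may be poor. Fallback, from 4 and 8 back to 9: the two partners are heated without any Lewis acid (toluene, BHT, 80–110 °C), conditions under which 1-alkoxy-3-silyloxy dienes add only to the C=C bond of enals. Because the side chain of 4 is enantiopure, the two facial modes give diastereomers, 9 and the facial diastereomer F1, which are separated by chromatography; 9 then continues at step 8.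

2. Step 20. Ring strain in the ten-membered ring may make intramolecular transmetalation slower than oligomerisation or protodeboronation. Fallback, from 19 back to 23, moving the ring closure to C5=C6 by metathesis: hydroboration of 19 with 9-BBN gives the alkylborane F3, which is coupled intermolecularly with 2-bromopropene (Pd(dppf)Cl2, AsPh3, Cs2CO3, DMF/H2O, rt) to give the isopentenyl compound F4. Swern oxidation of the primary silyl ether gives the aldehyde F5, and Wittig methylenation (Ph3P=CH2, THF, −78 → 0 °C) gives the diene F6. Ring-closing metathesis (second-generation Grubbs catalyst RuCl2(H2IMes)(PCy3)(=CHPh), toluene, 80 °C, 1 mM) should then give the Z-cycloalkene 23.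

3. Step 11. Enolisation may occur toward C13 instead of C11, or the C14 ether may be lost by β-elimination. Fallback, from 12 back to 14: reduction with LiBH(s-Bu)3 (THF, −78 °C) attacks from the face away from the axial C14 ether and should give the axial 12α-alcohol F2. Dehydration with Martin sulfurane, Ph2S[OC(CF3)2Ph]2 (CH2Cl2, 0 °C → rt), by anti elimination through the axial H-11 should give the trisubstituted alkene 14, bypassing 13.

Further compounds
F1 | step 7 | facial diastereomer of adduct 9 (all four ring stereocentres inverted, side chain unchanged) | O=C[C@]1(C)[C@H](OCc2ccc(OC)cc2)C=C(O[Si](C(C)C)(C(C)C)C(C)C)[C@H](C)[C@H]1C[C@H](O[Si](C)(C)C(C)(C)C)[C@H]1COC(C)(C)O1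
F2 | step 11 | 12α-alcohol from ketone 12 | C=C[C@H](OC(=O)CCC)[C@@]1(C)[C@@H](OCc2ccc(OC)cc2)C[C@@H](O)[C@@H](C)[C@@H]1C[C@H](O[Si](C)(C)C(C)(C)C)[C@H]1COC(C)(C)O1
F3 | step 20 | alkylborane (C4–9-BBN adduct of 19) | C1CCC2CCCC1B2CC[C@H](OC(=O)CCC)[C@@]3(C)[C@@H](OC(C)=O)C[C@@H]4O[C@]4(C)[C@@H]3C[C@H](O[Si](C)(C)C(C)(C)C)[C@H](O[Si](CC)(CC)CC)CO[Si](CC)(CC)CC
F4 | step 20 | isopentenyl compound (C2 chain CH2CH2C(CH3)=CH2; 6,7-bis-OTES) | C=C(C)CC[C@H](OC(=O)CCC)[C@@]1(C)[C@@H](OC(C)=O)C[C@@H]2O[C@]2(C)[C@@H]1C[C@H](O[Si](C)(C)C(C)(C)C)[C@H](O[Si](CC)(CC)CC)CO[Si](CC)(CC)CC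
F5 | step 20 | C6 aldehyde of the isopentenyl series | C=C(C)CC[C@H](OC(=O)CCC)[C@@]1(C)[C@@H](OC(C)=O)C[C@@H]2O[C@]2(C)[C@@H]1C[C@H](O[Si](C)(C)C(C)(C)C)[C@H](O[Si](CC)(CC)CC)C=O
F6 | step 20 | diene for ring-closing metathesis (C7 vinyl, C5 isopropenyl) | C=C(C)CC[C@H](OC(=O)CCC)[C@@]1(C)[C@@H](OC(C)=O)C[C@@H]2O[C@]2(C)[C@@H]1C[C@H](O[Si](C)(C)C(C)(C)C)[C@H](O[Si](CC)(CC)CC)C=C
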